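Amounts first: the substrate charged ends up shared among the species, and the question is how that sharing stands in larch, cedar and alder.

| setting | amber | green | larch | cedar | alder |
|---|---|---|---|---|---|
| substrate | 66 mM | 100 mM | 47 mM | 47 mM | 47 mM |
| gas | 17 mM (held) | 17 mM (held) | 17 mM (held) | 17 mM (held) | 17 mM (held) |
| remark | run made earlier | run made earlier |  |  |  |
| time |  |  | 12 min | 25 min | 50 min |

| run | time / min | open dimer / % | side product / % | substrate / % | over-reaction product / % | ring / % |
|---|---|---|---|---|---|---|
| amber | 0.667 | 1.4 | 0 | 96.1 | 0 | 0.1 |
| amber | 2.00 | 12.1 | 0.4 | 79.0 | 0.3 | 3.3 |
| amber | 3.00 | 21.5 | 0.4 | 66.1 | 1.3 | 5.5 |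
| amber | 5.00 | 34.3 | 1.6 | 44.7 | 5.6 | 8.6 |
| amber | 8.00 | 46.5 | 1.2 | 23.5 | 15.2 | 9.4 |
| green | 1.33 | 6.1 | 0.8 | 89.6 | 0.3 | 0.9 |
| green | 3.00 | 21.6 | 0.8 | 69.7 | 1.2 | 4.2 |
| green | 4.00 | 29.1 | 0.8 | 59.5 | 1.3 | 5.0 |
| green | 6.00 | 41.6 | 1.9 | 42.2 | 4.9 | 6.9 |
| green | 8.00 | 50.3 | 1.6 | 28.5 | 8.1 | 7.7 |

(scatter of a reading: 0.3 percentage points)

- in percentages every species weighs as the substrate in it: one open dimer or side product counts as two
- what was read earlier has a scatter of 0.3 percentage points, one standard deviation
- at the start none of the gas is in solution

* which of these there is most of at the end, counted by the substrate in it, larch (over-reaction product / side product / ring / open dimer / substrate)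
* which of these there is most of at the end, counted by the substrate in it, cedar (over-reaction product / side product / ring / open dimer / substrate)
* which of these there is most of at the end, counted by the substrate in it, alder (over-reaction product / side product / ring / open dimer / substrate)
* amount of the one of these that there is most of at the end, in percent of the substrate charged, larch
* amount of the one of these that there is most of at the end, in percent of the substrate charged, cedar
* amount of the one of these that there is most of at the end, in percent of the substrate charged, alder

Two of us read these runs differently. My colleague holds a chain, in which “The open dimer feeds the over-reaction product”. Given time, the dimer should therefore empty into that product. The forecast accordingly names over-reaction product for larch, over-reaction product for cedar and over-reaction product for alder, at 43 %, 76 % and 85 %.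

I hold a fork: open dimer is one end, and ring plus over-reaction product, counted together, is the other. My ground is that at 8.00 min the green run has more open dimer than the amber run, 50.3 % against 46.5 %, but less over-reaction product, 8.1 % against 15.2 %.

So I compare the gains of the two branches between 3.00 min and 8.00 min. In amber the dimer gains 25 percentage points and the other branch 18 points, a ratio of 1.40 at a mean [substrate] of 29.6 mM. In green the gains are 29 points and 10 points, a ratio of 2.76 at 49.1 mM.

The ratio is higher at the higher [substrate], so I take it as [substrate]/K, a selectivity factor that depends on concentration. K is the crossover concentration, the [substrate] at which the two branches gain equally. Amber reads 21.1 mM and green 17.8 mM, and I carry their mean, K = 19.4 mM.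

Now the balance of the substrate. Each bit lost at a given [substrate] gives the dimer a share [substrate]/([substrate] + K). Running this from the charge c down to nothing gives the dimer an end share of 1 − (K/c) ln(1 + c/K). For c = 47 mM that is 49.2 %, which leaves 50.8 % for the other branch, side product apart. That is my own reckoning for the whole charge, which I apply to alder at 50 min, and it differs from the forecast's 85 %. For larch at 12 min I accept the forecast's 8 % of substrate and ring near 10 %; taking that ring from the other branch's 50.8 % puts larch's over-reaction product under its dimer, a rough call, since those 8 % of substrate still have to be shared.

The simulation gives larch open dimer at 45.2 %, cedar over-reaction product at 51.7 % and alder over-reaction product at 52.3 %.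

    substrate + activator → activated form (k = 0.300 L mol⁻¹ s⁻¹)
    activated form → ring (k = 0.0110 s⁻¹)
    substrate + activated form → open dimer (k = 0.300 L mol⁻¹ s⁻¹)
    substrate + activated form → side product (k = 0.0100 L mol⁻¹ s⁻¹)
    activator + ring → over-reaction product (k = 0.640 L mol⁻¹ s⁻¹)
    gas ⇌ activator, rate k6*(csat - [activator]) (kL = 0.0110 s⁻¹)

Alder's open dimer stands at 46.1 %, a little under my 49.2 %, and is still 46.1 % at 500 min. For larch's flask charged with 12 mM of substrate, K gives the whole charge a dimer share of 22.1 %. In that neighbour over-reaction product leads, as my colleague's view has it: at 12.0 min, with 5.01 % of substrate left, that flask holds 66.3 % of over-reaction product and 18.7 % of open dimer.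

(The runs are calculated for substances that don't exist; noise was put on by code.)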